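Read the slopes. You asked for a quick number on the flask, and your hunch is a weak dependence on free catalyst; the two earlier runs can test that.

all flasks: starting material 20 mM
- zeta: second substrate 40 mM; solid reagent 12 mM; free catalyst 2.8 mM; run made earlier
- theta: second substrate 40 mM; solid reagent 12 mM; free catalyst 4.4 mM; run made earlier
- flask: second substrate 40.0 mM; solid reagent 12.0 mM; free catalyst 2.0 mM

| zeta: time / h | zeta: target / % | theta: time / h | theta: target / % |
|---|---|---|---|
| 2.50 | 3.6 | 1.33 | 1.4 |
| 6.00 | 14.7 | 3.00 | 6.7 |
| 12.0 | 35.0 | 8.00 | 28.8 |
| 20.0 | 47.0 | 20.0 | 50.0 |

(each reading ± 0.5 percentage points)

1. apparent order in free catalyst when 30% of the starting material are converted (percent change of the rate of making target for one percent more free catalyst charged)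
2. factor on the rate of making target when 30% of the starting material are converted if free catalyst is charged twice over

- as a solid, counted per litre of solution: solid reagent
- at the start none of the solid reagent is in solution
- what is bound to the catalyst counts as converted

Let s be the slope of target across the steep middle stretch of a run: 6.00 h to 12.0 h in zeta, 3.00 h to 8.00 h in theta. My quantity is the two-run order n, the logarithm of the slope ratio over the logarithm of the catalyst ratio:

s(theta)/s(zeta) = 1.31

catalyst ratio = 1.57

n = ln(1.31)/ln(1.57) = 0.591

That is a reading, with the scatter of 0.5 percentage points in each point, and it stays less than proportional. The flask's 2.0 mM lies below both runs, so using n there is a stretch. Held flat, it gives for a doubling: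

factor = 2^n = 1.51

The forecast says 0.6 and 1.45, a factor lower than my flat one, expecting that “the order should fall as catalyst rises”.

The flask gives an order of 0.54 and a factor of 1.35, and the same two-point order taken across that doubling, ln(1.35)/ln(2), reads 0.435, set beside the 0.591 read from the two runs.

    starting material + free catalyst ⇌ catalyst intermediate A (K = 330 /M, k = 87.0 /M/min)
    partner + catalyst intermediate A → free catalyst + target (k = 1.20 /M/min)
    second substrate + free catalyst ⇌ catalyst intermediate B (K = 13.0 /M, k = 2.70 /M/min)
    partner + catalyst intermediate B → free catalyst + second product (k = 1.60 /M/min)
    free catalyst ⇌ dormant form (K = 0.480, k = 0.00750 /min)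
    solid reagent ⇌ partner, rate k6*(cs6 - [partner]) while solid is left; crystals form when [partner] > cs6 (solubility = 11.0 mM, k = 0.00290 /min)

At 15.0 h in this flask, the step from starting material takes up free catalyst 9.6 times as fast as the step from second substrate, forward rates alone, and the flask then holds 7.15 mM of target against 0.985 mM of second product.

(All runs were generated by integration with made-up constants.)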